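Retrosynthesis: the 4'-O-silyl ether comes off last. Before that, ring A is opened at C4a-C5 and C7-C8, so C5-C6-C7 leaves with the C10 side chain as an (E)-alkenylmalonyl dichloride, while C8, C8a, C4a and C4 remain in a chiral 4-methoxy-6-methylene-dihydropyran.
Enabling feature: ring A is a phloroglucinol, the fully enolised form of a cyclohexane-1,3,5-trione, with oxygen on C5, C7 and C8a and donor carbons C4a, C6 and C8. The chain stands on C6, the middle atom of a C5-C6-C7 malonyl unit that is symmetric in itself, and the C8a-O1 and C4a-C4 bonds are shared with ring C. Two small chiral halves result, and no choice between C6 and C8 ever has to be made.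
Forward order: ring B arrives with the aldehyde, a hetero-Diels-Alder reaction of Brassard's diene makes ring C, and methylenation of the lactone carbonyl brings in C8. Ring A is formed last by a double C-acylation that also couples the terpenoid half.
Chain half: Knoevenagel condensation of (S)-citronellal with dimethyl malonate, then deconjugation, saponification and chlorination.
Stereochemistry: C2 (S) comes from the chiral diol catalyst of the cycloaddition, C3' (S) from (S)-citronellal, and the E C1'=C2' alkene from the deconjugative protonation.

Key step: step 9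

Assumption: the (R,R)-diol catalyst is taken to send the diene to the Si face of the aryl aldehyde, as in related cycloadditions of aryl aldehydes; if the first run shows the opposite sense, the equally available (S,S)-diol is used with no other change.

Step 1
Reactants: 1 methyl acetoacetate
Product: 3 methyl (E)-3-methoxybut-2-enoate, via methyl 3,3-dimethoxybutanoate 2 (not isolated)
Conditions: HC(OMe)3, cat. H2SO4, MeOH, rt to 50 °C; distil
Reagents that add atoms: trimethyl orthoformate, COC(OC)OC
Why: Acid-catalysed ketalisation of the ketone by the orthoester followed by loss of methanol is the standard enol etherification of a β-keto ester and should give the conjugated E enol ether as the thermodynamic isomer.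

Step 2
Reactants: 3 methyl (E)-3-methoxybut-2-enoate
Product: 5 Brassard's diene [(1E)-1,3-dimethoxy-1-(trimethylsilyloxy)buta-1,3-diene], via lithium dienolate 4 (not isolated)
Conditions: LiN(iPr)2, THF, -78 °C; Me3SiCl, -78 °C to rt; distil under reduced pressure
Reagents that add atoms: chlorotrimethylsilane, C[Si](C)(C)Cl
Why: Carbonyl-directed γ-deprotonation of the methyl group cis to the ester, followed by O-silylation of the extended enolate, is the established silyl ketene acetal formation that delivers this diene.

Step 3
Reactants: 5 Brassard's diene; 6 4-(tert-butyldimethylsilyloxy)benzaldehyde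
Product: 8 (S)-6-[4-(tert-butyldimethylsilyloxy)phenyl]-4-methoxy-5,6-dihydro-2H-pyran-2-one, via silyl orthoester cycloadduct 7 (not isolated)
Conditions: (4R,5R)-2,2-dimethyl-α,α,α',α'-tetra(naphthalen-1-yl)-1,3-dioxolane-4,5-dimethanol (20 mol %), toluene, -40 °C; cat. CF3CO2H, CH2Cl2, 0 °C; recrystallise
Reagents that add atoms: none
Why: In this catalytic asymmetric hetero-Diels-Alder reaction under hydrogen-bond activation, the chiral diol binds the aldehyde oxygen and covers its Re face, so the diene terminus bonds to the Si face and sets the future C2 as S, adduct 7 collapses to the lactone with loss of the silyl methyl ether, and crystallisation should raise the enantiopurity.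

Step 4
Reactants: 8 (S)-6-[4-(tert-butyldimethylsilyloxy)phenyl]-4-methoxy-5,6-dihydro-2H-pyran-2-one
Product: 9 (S)-2-[4-(tert-butyldimethylsilyloxy)phenyl]-4-methoxy-6-methylene-3,6-dihydro-2H-pyran
Conditions: Cp2TiMe2, toluene, 70 °C, dark; dilute with hexane, filter through Et3N-washed basic alumina; use at once
Reagents that add atoms: dimethyltitanocene Cp2TiMe2, C[Ti+2]C.c1cc[cH-]c1.c1cc[cH-]c1
Why: In the Petasis methylenation the thermally formed titanium methylidene converts lactone and unsaturated ester carbonyls into enol ethers by [2+2] cycloaddition and cycloreversion, under non-acidic conditions that leave the aryl silyl ether, the methyl enol ether and the benzylic stereocentre untouched.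

Step 5
Reactants: 10 (S)-citronellal; 11 dimethyl malonate
Product: 12 dimethyl 2-[(3S)-3,7-dimethyloct-6-en-1-ylidene]malonate
Conditions: piperidine (cat.), AcOH (cat.), 4 Å sieves, CH2Cl2, 0 °C to rt
Reagents that add atoms: none
Why: Knoevenagel condensation under piperidinium acetate catalysis is the usual entry to citronellylidene malonates; at room temperature and without a Lewis acid the intramolecular ene reaction of the product should not start, and the β-stereocentre is not enolisable.

Step 6
Reactants: 12 dimethyl 2-[(3S)-3,7-dimethyloct-6-en-1-ylidene]malonate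
Product: 14 dimethyl 2-[(1E,3S)-3,7-dimethylocta-1,6-dien-1-yl]malonate, via lithium malonate dienolate 13 (not isolated)
Conditions: LiN(SiMe3)2, THF, -78 °C; cannulate into AcOH/THF, -78 °C
Reagents that add atoms: none
Why: In this deconjugative protonation of an alkylidene malonate the silylamide removes a C2' proton from the conformer that keeps the C3' substituent away from the cis ester (allylic 1,3-strain), so extended enolate 13 carries an E C1'=C2' bond, and fast cold protonation occurs at the α-carbon while C3'-H is never removed.

Step 7
Reactants: 14 dimethyl 2-[(1E,3S)-3,7-dimethylocta-1,6-dien-1-yl]malonate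
Product: 16 2-[(1E,3S)-3,7-dimethylocta-1,6-dien-1-yl]malonic acid, via dilithium malonate 15 (not isolated)
Conditions: LiOH, THF/MeOH/H2O, 0 °C to rt; 1 M HCl to pH 2, 0 °C; extract, concentrate below 20 °C
Reagents that add atoms: lithium hydroxide, [Li+].[OH-]
Why: Saponification of a monosubstituted malonate followed by cold acidification is routine for arylmalonates, which are equally C-H acidic and equally prone to decarboxylation, and acidification should again protonate the delocalised anion at the α-carbon and keep the E alkene out of conjugation.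

Step 8
Reactants: 16 2-[(1E,3S)-3,7-dimethylocta-1,6-dien-1-yl]malonic acid
Product: 17 2-[(1E,3S)-3,7-dimethylocta-1,6-dien-1-yl]malonyl dichloride
Conditions: (COCl)2, cat. HCONMe2, CH2Cl2, 0 °C; evaporate below 20 °C; use at once as a CH2Cl2 solution
Reagents that add atoms: oxalyl chloride, O=C(Cl)C(=O)Cl
Why: Acid chloride formation with oxalyl chloride under Vilsmeier-type catalysis is the mild route to substituted malonyl dichlorides, is tolerated by the trisubstituted alkene as in the citronellic acid series, and gives only gaseous by-products, so the crude dichloride can be used without heating.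

Step 9
Reactants: 9 (S)-2-[4-(tert-butyldimethylsilyloxy)phenyl]-4-methoxy-6-methylene-3,6-dihydro-2H-pyran; 17 2-[(1E,3S)-3,7-dimethylocta-1,6-dien-1-yl]malonyl dichloride
Product: 20 (2S)-2-[4-(tert-butyldimethylsilyloxy)phenyl]-6-[(1E,3S)-3,7-dimethylocta-1,6-dien-1-yl]-5,7-dihydroxychroman-4-one (4'-O-TBS ether of the target), via C8-monoacylated dienol ether 18 (not isolated), via 4-methoxy-2H-chromene 19 (not isolated)
Conditions: 2,6-di-tert-butyl-4-methylpyridine (2.2 equiv), CH2Cl2 (ca. 5 mM), -78 °C, 9 and 17 (1 equiv each) added simultaneously by syringe pump, then to rt, subdued light; NaOAc/AcOH buffer pH 4.5, THF/H2O, 0 °C to rt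
Reagents that add atoms: water, O
Why: Proposed new method: the two ether oxygens (O1 on C8a, OMe on C4) turn the s-trans-locked diene of 9, which cannot act as a Diels-Alder diene, into a C8/C4a 1,3-dinucleophile, so C8 attacks one acyl chloride of 17 (or the chlorocarbonylketene formed from it by loss of HCl) and the hindered pyridine takes the C8 proton to give push-pull dienol ether 18. In 18 the carbon C4a, still the β-carbon of the C4 methyl enol ether, attacks the second acyl chloride in a 6-(enolexo)-exo-trig C-acylation that closes the carbocycle C4a-C5-C6-C7-C8-C8a, the only ring formed (ring A). Loss of the C4a proton and proton shifts from C6 and C3 to the oxygens on C7 and C5 then aromatise the ring to 5,7-diol 19, an irreversible sink, and the mildly acidic buffer hydrolyses its very electron-rich 4-methyl enol ether to the C4 ketone of 20. The closest known reaction types are the Effenberger cyclization of enol ethers with malonyl dichloride to cyclic triones and the [3+3] cyclization of 1,3-dioxygenated butadienes with 1,3-dielectrophiles to phenols. No stereocentre is created, and C2 (no neighbouring carbonyl until the hydrolysis) and C3' (outside every enolisable position) are carried through unchanged. The step needs C- rather than O-acylation, closure to a benzene rather than a 2-pyranone, and the chain on C6 rather than C8; both enol oxygens are alkylated (O1 inside ring C, O4 as its methyl ether), which leaves no enol OH to be acylated, the two acyl chlorides of 17 are equivalent, so it does not matter whether C8 or C4a reacts first, and pseudo-high dilution disfavours 2:1 adducts.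

Step 10
Reactants: 20 4'-O-TBS ether of the target
Product: 21 (2S)-6-[(1E,3S)-3,7-dimethylocta-1,6-dien-1-yl]-5,7-dihydroxy-2-(4-hydroxyphenyl)chroman-4-one (CNP0150993.1)
Conditions: KHF2, MeOH, rt
Reagents that add atoms: none
Why: In this fluoride-mediated desilylation KHF2 in methanol cleaves phenolic TBS ethers at room temperature in a weakly acidic medium, which avoids both the base-induced retro-oxa-Michael opening (C2 epimerisation, 6/8 scrambling) and the strong-acid or thermal cyclisation of the o-hydroxystyrene chain.

Compound list
1 | methyl acetoacetate | CC(=O)CC(=O)OC | starting material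
2 | methyl 3,3-dimethoxybutanoate (not isolated) | COC(=O)CC(C)(OC)OC | intermediate
3 | methyl (E)-3-methoxybut-2-enoate | CO/C(C)=C/C(=O)OC | intermediate
4 | lithium dienolate of 3 (not isolated) | C=C(OC)/C=C(OC)/[O-].[Li+] | intermediate
5 | Brassard's diene, (1E)-1,3-dimethoxy-1-(trimethylsilyloxy)buta-1,3-diene | C=C(OC)/C=C(OC)/O[Si](C)(C)C | intermediate
6 | 4-(tert-butyldimethylsilyloxy)benzaldehyde | O=Cc1ccc(O[Si](C)(C)C(C)(C)C)cc1 | starting material
7 | (6S)-6-[4-(tert-butyldimethylsilyloxy)phenyl]-2,4-dimethoxy-2-(trimethylsilyloxy)-5,6-dihydro-2H-pyran, C2 of the pyran undefined (not isolated) | COC1(O[Si](C)(C)C)C=C(OC)C[C@@H](c2ccc(O[Si](C)(C)C(C)(C)C)cc2)O1 | intermediate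
8 | (S)-6-[4-(tert-butyldimethylsilyloxy)phenyl]-4-methoxy-5,6-dihydro-2H-pyran-2-one | O=C1C=C(OC)C[C@@H](c2ccc(O[Si](C)(C)C(C)(C)C)cc2)O1 | intermediate
9 | (S)-2-[4-(tert-butyldimethylsilyloxy)phenyl]-4-methoxy-6-methylene-3,6-dihydro-2H-pyran | C=C1C=C(OC)C[C@@H](c2ccc(O[Si](C)(C)C(C)(C)C)cc2)O1 | intermediate
10 | (S)-citronellal | CC(C)=CCC[C@H](C)CC=O | starting material
11 | dimethyl malonate | COC(=O)CC(=O)OC | starting material
12 | dimethyl 2-[(3S)-3,7-dimethyloct-6-en-1-ylidene]malonate | CC(C)=CCC[C@H](C)CC=C(C(=O)OC)C(=O)OC | intermediate
13 | lithium extended enolate of 12, E C1'=C2' bond (not isolated) | CC(C)=CCC[C@H](C)/C=C/C(C(=O)OC)=C(OC)[O-].[Li+] | intermediate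
14 | dimethyl 2-[(1E,3S)-3,7-dimethylocta-1,6-dien-1-yl]malonate | CC(C)=CCC[C@H](C)/C=C/C(C(=O)OC)C(=O)OC | intermediate
15 | dilithium 2-[(1E,3S)-3,7-dimethylocta-1,6-dien-1-yl]malonate (not isolated) | CC(C)=CCC[C@H](C)/C=C/C(C(=O)[O-])C(=O)[O-].[Li+].[Li+] | intermediate
16 | 2-[(1E,3S)-3,7-dimethylocta-1,6-dien-1-yl]malonic acid | CC(C)=CCC[C@H](C)/C=C/C(C(=O)O)C(=O)O | intermediate
17 | 2-[(1E,3S)-3,7-dimethylocta-1,6-dien-1-yl]malonyl dichloride | CC(C)=CCC[C@H](C)/C=C/C(C(=O)Cl)C(=O)Cl | intermediate
18 | C8-monoacylated dienol ether: 9 carrying the ClC(=O)-CH(alkenyl)-C(=O)- group on the exocyclic carbon, acyl group cis to C4a, malonyl CH undefined (not isolated) | CC(C)=CCC[C@H](C)/C=C/C(C(=O)Cl)C(=O)/C=C1\C=C(OC)C[C@@H](c2ccc(O[Si](C)(C)C(C)(C)C)cc2)O1 | intermediate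
19 | (2S)-2-[4-(tert-butyldimethylsilyloxy)phenyl]-6-[(1E,3S)-3,7-dimethylocta-1,6-dien-1-yl]-4-methoxy-2H-chromene-5,7-diol (not isolated) | CC(C)=CCC[C@H](C)/C=C/c1c(O)cc2c(c1O)C(OC)=C[C@@H](c1ccc(O[Si](C)(C)C(C)(C)C)cc1)O2 | intermediate
20 | (2S)-2-[4-(tert-butyldimethylsilyloxy)phenyl]-6-[(1E,3S)-3,7-dimethylocta-1,6-dien-1-yl]-5,7-dihydroxychroman-4-one | CC(C)=CCC[C@H](C)/C=C/c1c(O)cc2c(c1O)C(=O)C[C@@H](c1ccc(O[Si](C)(C)C(C)(C)C)cc1)O2 | intermediate
21 | (2S)-6-[(1E,3S)-3,7-dimethylocta-1,6-dien-1-yl]-5,7-dihydroxy-2-(4-hydroxyphenyl)chroman-4-one, CNP0150993.1 | CC(C)=CCC[C@H](C)/C=C/c1c(O)cc2c(c1O)C(=O)C[C@@H](c1ccc(O)cc1)O2 | target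

Total step count: 10.
Longest linear sequence: 6 steps (1, 2, 3, 4, 9, 10). The chain branch 5, 6, 7, 8, 9, 10 is equally long.

Steps most likely to fail

1. Step 9 (proposed new method).
- What may go wrong: intermolecular acylation may outrun ring closure and lead to oligomerisation. The dienol ether may be protonated and its double bond may migrate before it is acylated. The ketene formed by loss of HCl may condense with itself. Acylation at O1 may be followed by ionisation of the benzylic C2-O1 bond, with loss of the C2 configuration.
- Fallback (known chemistry only): the late construction of ring A is given up, and the chain is attached to a finished flavanone by cross-coupling. The fallback sets out from (S)-citronellal 10 and comes back to the route at target 21.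
- Aldehyde 10 is treated with nonafluorobutanesulfonyl fluoride and tert-butylimino-tri(pyrrolidino)phosphorane in DMF to give the enol nonaflate F1, which eliminates in the same flask to (S)-3,7-dimethyloct-6-en-1-yne F2. Hydrostannation (Bu3SnH, cat. PdCl2(PPh3)2, THF) gives the (E)-alkenylstannane F3.
- Bought (2S)-naringenin F4 is silylated at its two non-chelated phenols (TBSCl, imidazole, DMF) to the 7,4'-bis-O-TBS ether F5. N-iodosuccinimide in DMF, which attacks 5-hydroxy-7-alkoxyflavonoids next to the free chelated 5-OH, gives the 6-iodide F6, whose regiochemistry is to be confirmed before going on.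
- A base-free Stille coupling of F3 with F6 (Pd2(dba)3, AsPh3, N-methylpyrrolidone, 45 °C) should give the bis-silyl ether of the target F7. The conditions of step 10 then remove both phenolic silyl groups to give 21.

2. Step 7.
- What may go wrong: the delocalised anion may be reprotonated at the γ-carbon in aqueous base (reconjugation), after which hydroxide addition and retro-Knoevenagel cleavage follow. The hydrolysis may stall at the half ester. The diacid may decarboxylate during acidification and concentration.
- Fallback: ester hydrolysis is avoided altogether, and the second carboxyl group is brought in by carboxylation. The fallback sets out from (S)-citronellal 10 and comes back at dilithium malonate 15.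
- Heating 10 with malonic acid and catalytic piperidinium acetate in DMSO at 100 °C (modified Knoevenagel condensation) passes through the alkylidenemalonic acid F8. This decarboxylates with a shift of the double bond to (3E,5S)-5,9-dimethyldeca-3,8-dienoic acid F9.
- Two equivalents of LiN(iPr)2 in THF (-78 to 0 °C) give the dilithium dienediolate F10. Its α-carboxylation with CO2 at -78 °C gives 15 directly, which is acidified cold to 16 as in step 7.

3. Step 4.
- What may go wrong: methylenation of the electron-rich vinylogous carbonate carbonyl may be sluggish at a temperature where the product already degrades. The exocyclic double bond may migrate into the ring, followed by electrocyclic opening of the resulting 2H-pyran. The dienol ether may hydrolyse on the adsorbent.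
- Fallback: the titanium carbene is replaced by a carbanion addition and elimination (modified Julia olefination of lactones). The fallback sets out from lactone 8 and comes back at methylenepyran 9.
- 2-(Methylsulfonyl)-1,3-benzothiazole is lithiated with LiN(SiMe3)2 in THF at -78 °C and added to 8 to give the hemiketal sulfone F11. DBU in THF at rt then triggers the Smiles rearrangement and fragmentation to 9 under basic, metal-free conditions at ambient temperature.

Further compounds
F1 | step 9 | (3S)-3,7-dimethylocta-1,6-dien-1-yl nonafluorobutane-1-sulfonate, enol double bond geometry undefined | CC(C)=CCC[C@H](C)C=COS(=O)(=O)C(F)(F)C(F)(F)C(F)(F)C(F)(F)F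
F2 | step 9 | (S)-3,7-dimethyloct-6-en-1-yne | CC(C)=CCC[C@H](C)C#C
F3 | step 9 | tributyl[(1E,3S)-3,7-dimethylocta-1,6-dien-1-yl]stannane | CC(C)=CCC[C@H](C)/C=C/[Sn](CCCC)(CCCC)CCCC
F4 | step 9 | (2S)-naringenin (bought partner of the fallback) | O=C1C[C@@H](c2ccc(O)cc2)Oc2cc(O)cc(O)c21
F5 | step 9 | (2S)-7-(tert-butyldimethylsilyloxy)-2-[4-(tert-butyldimethylsilyloxy)phenyl]-5-hydroxychroman-4-one | O=C1C[C@@H](c2ccc(O[Si](C)(C)C(C)(C)C)cc2)Oc2cc(O[Si](C)(C)C(C)(C)C)cc(O)c21
F6 | step 9 | (2S)-7-(tert-butyldimethylsilyloxy)-2-[4-(tert-butyldimethylsilyloxy)phenyl]-5-hydroxy-6-iodochroman-4-one | O=C1C[C@@H](c2ccc(O[Si](C)(C)C(C)(C)C)cc2)Oc2cc(O[Si](C)(C)C(C)(C)C)c(I)c(O)c21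
F7 | step 9 | 7,4'-bis-O-TBS ether of the target | CC(C)=CCC[C@H](C)/C=C/c1c(O[Si](C)(C)C(C)(C)C)cc2c(c1O)C(=O)C[C@@H](c1ccc(O[Si](C)(C)C(C)(C)C)cc1)O2
F8 | step 7 | 2-[(3S)-3,7-dimethyloct-6-en-1-ylidene]malonic acid | CC(C)=CCC[C@H](C)CC=C(C(=O)O)C(=O)O
F9 | step 7 | (3E,5S)-5,9-dimethyldeca-3,8-dienoic acid | CC(C)=CCC[C@H](C)/C=C/CC(=O)O
F10 | step 7 | dilithium dienediolate of F9 | CC(C)=CCC[C@H](C)/C=C/C=C([O-])[O-].[Li+].[Li+]
F11 | step 4 | (6S)-2-[(1,3-benzothiazol-2-ylsulfonyl)methyl]-6-[4-(tert-butyldimethylsilyloxy)phenyl]-4-methoxy-5,6-dihydro-2H-pyran-2-ol, C2 of the pyran undefined | OC1(CS(=O)(=O)c2nc3ccccc3s2)C=C(OC)C[C@@H](c2ccc(O[Si](C)(C)C(C)(C)C)cc2)O1
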